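Assumption: the presumed biosynthesis is taken as (a) epoxidation of an O-prenylated methylcatechol and 6-exo attack of the neighbouring phenol (benzodioxane), then (b) ionisation of the lactol of a reduced tenellone-type benzophenone aldehyde at the diarylmethyl carbon and capture by the C-prenyl group (indane); compounds 1, 4, 9 and 11 are taken as catalogue chemicals.

## Retrosynthetic overview

1. 19 ⇐ MOM ether 17 ⇐ lactol 16: the indane C–C bond comes from cyclisation of a diarylmethyl cation onto the ortho-prenyl group, ended by E1 to the isopropylidene. A chiral counter-anion sets the benzylic centre; this is the last ring formed.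
2. 16 ⇐ aryl bromide 8 + aldehyde 12 + DMF: aryllithium addition, then formylation of the ring C–H flanked by the new alkoxide and the OMOM group, in one flask.
3. 8 ⇐ bromocatechol 3 + (R)-epoxy tosylate 6: O-alkylation, then 6-exo epoxide opening by the phenoxide with inversion; this is the first ring formed and sets the dioxane centre.
4. 3 ⇐ 1 (Dakin); 6 ⇐ prenol 4 (asymmetric epoxidation); 12 ⇐ 9 (MOM ether, Stille prenylation). Both benzene rings are bought.

## Route

Step 1
Reactants: 1 3-bromo-2-hydroxy-5-methylbenzaldehyde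
Product: 3 3-bromo-5-methylbenzene-1,2-diol, via aryl formate 2 (not isolated)
Conditions: 30% aq. H2O2 (1.2 equiv), NaOH (1.1 equiv), THF/H2O, 0 °C → rt, argon; then 1 M HCl
Reagents that add atoms: hydrogen peroxide (OO)
Why: Dakin oxidation: the hydroperoxide anion adds to the ortho-hydroxy aldehyde, the electron-rich aryl group migrates to oxygen and formate 2 is saponified in the same flask; no stereocentre.

Step 2
Reactants: 4 3-methylbut-2-en-1-ol
Product: 6 [(2R)-3,3-dimethyloxiran-2-yl]methyl 4-methylbenzenesulfonate, via epoxy alcohol 5 (not isolated)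
Conditions: Ti(OiPr)4 (5 mol %), D-(−)-diisopropyl tartrate (7 mol %), t-BuOOH (1.5 equiv), 4 Å MS, CH2Cl2, −20 °C; then P(OMe)3; then 4-MeC6H4SO2Cl, Et3N, 4-(dimethylamino)pyridine (cat.), −10 °C
Reagents that add atoms: tert-butyl hydroperoxide (CC(C)(C)OO); 4-methylbenzenesulfonyl chloride (Cc1ccc(cc1)S(Cl)(=O)=O)
Why: Sharpless asymmetric epoxidation of a primary allylic alcohol, in which the D-(−)-tartrate complex delivers oxygen to the face that gives the (2R)-epoxy alcohol (about 90–94% ee; the minor antipode ends as a separable diastereomer of 19), followed by tosylation in the flask because the free epoxy alcohol is volatile and water-soluble.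

Step 3
Reactants: 3 3-bromo-5-methylbenzene-1,2-diol; 6 [(2R)-3,3-dimethyloxiran-2-yl]methyl 4-methylbenzenesulfonate
Product: 8 2-[(2S)-8-bromo-6-methyl-2,3-dihydro-1,4-benzodioxin-2-yl]propan-2-ol, via epoxy ether phenolate 7 (not isolated)
Conditions: NaH (2.2 equiv), DMSO, rt, argon; then 6 (1.0 equiv), rt → 60 °C; aq. NH4Cl
Reagents that add atoms: none
Why: Williamson etherification then biomimetic 6-exo-tet epoxide opening: in the catechol dianion the oxygen remote from bromine is the less stabilised and less hindered one and displaces the primary tosylate, after which the remaining phenoxide attacks the secondary epoxide carbon from the back (inversion, (R)-epoxide → (2S)-dioxane) and not the tertiary carbon, which would need a 7-endo path.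

Step 4
Reactants: 9 2-bromo-5-hydroxybenzaldehyde
Product: 10 2-bromo-5-(methoxymethoxy)benzaldehyde
Conditions: MeOCH2Cl, i-Pr2NEt, CH2Cl2, 0 °C → rt
Reagents that add atoms: chloromethyl methyl ether (COCCl)
Why: O-alkylation of the phenol (SN2 on the chloromethyl ether); the MOM group protects the phenol and later serves as the ortho-directing group; no stereocentre.

Step 5
Reactants: 10 2-bromo-5-(methoxymethoxy)benzaldehyde; 11 tributyl(3-methylbut-2-en-1-yl)stannane
Product: 12 5-(methoxymethoxy)-2-(3-methylbut-2-en-1-yl)benzaldehyde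
Conditions: Pd(PPh3)4 (5 mol %), DMF, 95 °C
Reagents that add atoms: none
Why: Stille coupling: oxidative addition into the aldehyde-activated C–Br bond and transfer of the allyl group at its tin-bearing carbon give the linear prenyl arene, and the allylstannane does not add to the free aldehyde without a Lewis acid; no stereocentre.

Step 6
Reactants: 8 2-[(2S)-8-bromo-6-methyl-2,3-dihydro-1,4-benzodioxin-2-yl]propan-2-ol; 12 5-(methoxymethoxy)-2-(3-methylbut-2-en-1-yl)benzaldehyde
Product: 16 3-[(2S)-2-(2-hydroxypropan-2-yl)-6-methyl-2,3-dihydro-1,4-benzodioxin-8-yl]-7-(methoxymethoxy)-4-(3-methylbut-2-en-1-yl)-1,3-dihydro-2-benzofuran-1-ol, via aryllithium 13 (not isolated), via dilithium dialkoxide 14 (not isolated), via trilithio species 15 (not isolated)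
Conditions: 8, n-BuLi (2.1 equiv), THF, −78 °C; then 12 (0.95 equiv), −78 °C; then s-BuLi (1.3 equiv), −78 → −40 °C; then DMF, −78 °C → rt; aq. NH4Cl
Reagents that add atoms: N,N-dimethylformamide (CN(C)C=O)
Why: Bromine–lithium exchange on the alkoxide of 8 gives 13, whose 1,2-addition to 12 gives the carbinol dialkoxide 14; the new lithium alkoxide and the OMOM group flank the same ring C–H and cooperate in a directed ortho-metalation (complex-induced proximity, as in alkoxide/OMOM- and α-amino-alkoxide-directed lithiations) to give 15, which DMF formylates, and the hydroxy aldehyde closes to lactol 16 on work-up; the carbinol and lactol centres form as mixtures and both are erased in step 7.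

Step 7
Reactants: 16 3-[(2S)-2-(2-hydroxypropan-2-yl)-6-methyl-2,3-dihydro-1,4-benzodioxin-8-yl]-7-(methoxymethoxy)-4-(3-methylbut-2-en-1-yl)-1,3-dihydro-2-benzofuran-1-ol
Product: 19 diaporindene G, via methoxymethyl ether 17 (not isolated), via bis-silyl ether 18 (not isolated)
Conditions: HN[P(=NSO2CF3)(O2C20H10Ar2)]2 (imidodiphosphorimidate from two homochiral 3,3′-diaryl-1,1′-binaphthalene-2,2′-diolate units, Ar = 3,5-(CF3)2C6H3; 5 mol %; the antipode that furnishes the (3R) product), 5 Å MS, degassed CHCl3, −40 → −20 °C; then 2,2′-bipyridyl (4 equiv), Me3SiOTf (3 equiv), CH2Cl2, 0 °C → rt; then H2O, aq. citric acid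
Reagents that add atoms: none
Why: Proposed new method: the confined strong acid protonates the lactol ring oxygen and the C–O bond at the diarylmethyl carbon breaks (the acetal carbon is released as the aldehyde), giving an ortho-alkoxy-stabilised diarylmethyl cation paired with the chiral imidodiphosphorimidate anion, to one face of which the prenyl double bond adds 5-exo (biomimetic cation–olefin cyclisation) before the tertiary cation loses the ring proton to the anion (E1, Zaitsev) to give the isopropylidene, so the benzylic centre (3R) is set by the catalyst and all four lactol diastereomers converge through the planar cation (closest known: contact-ion-pair substitutions of allylic and diarylmethyl alcohols with chiral N-triflylphosphoramides and imidodiphosphorimidate-catalysed cationic cyclisations; the sense of induction must be checked in the first run), after which the Me3SiOTf–2,2′-bipyridyl method exchanges the aryl MOM ether for a silyl ether that water cleaves without an acid strong enough to move the double bond.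

## Compound list

1 | 3-bromo-2-hydroxy-5-methylbenzaldehyde | Cc1cc(Br)c(O)c(C=O)c1 | starting material
2 | 3-bromo-2-hydroxy-5-methylphenyl formate | Cc1cc(Br)c(O)c(OC=O)c1 | intermediate
3 | 3-bromo-5-methylbenzene-1,2-diol | Cc1cc(O)c(O)c(Br)c1 | intermediate
4 | 3-methylbut-2-en-1-ol (prenol) | CC(C)=CCO | starting material
5 | [(2R)-3,3-dimethyloxiran-2-yl]methanol | CC1(C)O[C@@H]1CO | intermediate
6 | [(2R)-3,3-dimethyloxiran-2-yl]methyl 4-methylbenzenesulfonate | CC1(C)O[C@@H]1COS(=O)(=O)c1ccc(C)cc1 | intermediate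
7 | sodium 2-bromo-6-{[(2R)-3,3-dimethyloxiran-2-yl]methoxy}-4-methylphenolate | [Na+].[O-]c1c(Br)cc(C)cc1OC[C@H]1OC1(C)C | intermediate
8 | 2-[(2S)-8-bromo-6-methyl-2,3-dihydro-1,4-benzodioxin-2-yl]propan-2-ol (ring oxygen next to the C–Br carbon carries the stereocentre) | Cc1cc(Br)c2O[C@H](C(C)(C)O)COc2c1 | intermediate
9 | 2-bromo-5-hydroxybenzaldehyde | O=Cc1cc(O)ccc1Br | starting material
10 | 2-bromo-5-(methoxymethoxy)benzaldehyde | COCOc1ccc(Br)c(C=O)c1 | intermediate
11 | tributyl(3-methylbut-2-en-1-yl)stannane | CCCC[Sn](CCCC)(CCCC)CC=C(C)C | starting material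
12 | 5-(methoxymethoxy)-2-(3-methylbut-2-en-1-yl)benzaldehyde | COCOc1ccc(CC=C(C)C)c(C=O)c1 | intermediate
13 | lithium 2-[(2S)-8-lithio-6-methyl-2,3-dihydro-1,4-benzodioxin-2-yl]propan-2-olate | Cc1cc([Li])c2O[C@H](C(C)(C)O[Li])COc2c1 | intermediate
14 | dilithium dialkoxide of [(2S)-2-(2-hydroxypropan-2-yl)-6-methyl-2,3-dihydro-1,4-benzodioxin-8-yl][5-(methoxymethoxy)-2-(3-methylbut-2-en-1-yl)phenyl]methanol (both carbinol configurations) | COCOc1ccc(CC=C(C)C)c(c1)C(O[Li])c1cc(C)cc2c1O[C@H](C(C)(C)O[Li])CO2 | intermediate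
15 | ring-lithiated derivative of 14 (lithium on the carbon between the carbinol-bearing carbon and the OMOM carbon) | COCOc1ccc(CC=C(C)C)c(C(O[Li])c2cc(C)cc3c2O[C@H](C(C)(C)O[Li])CO3)c1[Li] | intermediate
16 | 3-[(2S)-2-(2-hydroxypropan-2-yl)-6-methyl-2,3-dihydro-1,4-benzodioxin-8-yl]-7-(methoxymethoxy)-4-(3-methylbut-2-en-1-yl)-1,3-dihydro-2-benzofuran-1-ol (mixture at C1 and C3; ring-chain tautomer of the hydroxy aldehyde) | COCOc1ccc(CC=C(C)C)c2c1C(O)OC2c1cc(C)cc2c1O[C@H](C(C)(C)O)CO2 | intermediate
17 | (3R)-3-[(2S)-2-(2-hydroxypropan-2-yl)-6-methyl-2,3-dihydro-1,4-benzodioxin-8-yl]-5-(methoxymethoxy)-2-(propan-2-ylidene)-2,3-dihydro-1H-indene-4-carbaldehyde | CC(C)=C1Cc2ccc(OCOC)c(C=O)c2[C@@H]1c1cc(C)cc2c1O[C@H](C(C)(C)O)CO2 | intermediate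
18 | bis(trimethylsilyl) ether of 19 (phenol and tertiary alcohol silylated) | CC(C)=C1Cc2ccc(O[Si](C)(C)C)c(C=O)c2[C@@H]1c1cc(C)cc2c1O[C@H](C(C)(C)O[Si](C)(C)C)CO2 | intermediate
19 | diaporindene G, (3R)-5-hydroxy-3-[(2S)-2-(2-hydroxypropan-2-yl)-6-methyl-2,3-dihydro-1,4-benzodioxin-8-yl]-2-(propan-2-ylidene)-2,3-dihydro-1H-indene-4-carbaldehyde | CC(C)=C1Cc2ccc(O)c(C=O)c2[C@@H]1c1cc(C)cc2c1O[C@H](C(C)(C)O)CO2 | target

## Step count and risks

Total steps: 7. Longest linear sequence: 4 steps (1 → 3 → 8 → 16 → 19; the arms from 4 and from 9 are equally long).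

**Step 7 (most likely to fail).** Three things are untested. The facial selectivity of the chiral ion pair at the benzylic carbon is unknown. The tertiary cation may lose a methyl proton (prop-1-en-2-yl isomer) instead of the ring proton. The lactol can also detour through an isobenzofuran, and further acid can move the double bond into the five-membered ring.

Fallback, from 16 back to 17: lactol 16 is ionised with an achiral acid (Bi(OTf)3, 5 mol %, CH2Cl2, −40 °C). This gives 17 and its benzylic epimer, (3S)-3-[(2S)-2-(2-hydroxypropan-2-yl)-6-methyl-2,3-dihydro-1,4-benzodioxin-8-yl]-5-(methoxymethoxy)-2-(propan-2-ylidene)-2,3-dihydro-1H-indene-4-carbaldehyde F2, together with the kinetic alkene isomers 3-[(2S)-2-(2-hydroxypropan-2-yl)-6-methyl-2,3-dihydro-1,4-benzodioxin-8-yl]-5-(methoxymethoxy)-2-(prop-1-en-2-yl)-2,3-dihydro-1H-indene-4-carbaldehyde F1. A hydrogen-atom-transfer isomerisation then moves the disubstituted double bond of F1 into the tetrasubstituted position, so the mixture converges on 17 and F2. It uses the trivalent cobalt salen chloride CoCl(C36H52N2O2), whose ligand is N,N′-bis(3,5-di-tert-butylsalicylidene)cyclohexane-1,2-diamine, with catalytic PhSiH3 in benzene at rt. The two diastereomers are separated by preparative HPLC, and 17 is carried through the deprotection half of step 7. Stereocontrol is thus replaced by separation, and the alkene position is set by a radical isomerisation instead of the E1 step.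

**Step 6.** The butyllithium may remove the benzylic/allylic prenyl proton instead of the ring proton, and the polylithiated aggregate may react sluggishly.

Fallback, from 12 back to 19: aldehyde 12 is masked in the flask as lithium [5-(methoxymethoxy)-2-(3-methylbut-2-en-1-yl)phenyl][methyl(2-(dimethylamino)ethyl)amino]methanolate F3 (LiN(Me)CH2CH2NMe2, THF, −20 °C). n-BuLi metalates it between the chelating amino alkoxide and the OMOM group to give its ring-lithiated derivative F4. DMF and aqueous work-up then give 3-(methoxymethoxy)-6-(3-methylbut-2-en-1-yl)benzene-1,2-dicarbaldehyde F5. Aqueous HCl in THF removes the MOM group to give 3-hydroxy-6-(3-methylbut-2-en-1-yl)benzene-1,2-dicarbaldehyde F6. After deprotonation with LiN(SiMe3)2, the phenoxide deactivates the neighbouring aldehyde, so aryllithium 13 adds to the aldehyde next to the prenyl group. This gives 3-[(2S)-2-(2-hydroxypropan-2-yl)-6-methyl-2,3-dihydro-1,4-benzodioxin-8-yl]-4-(3-methylbut-2-en-1-yl)-1,3-dihydro-2-benzofuran-1,7-diol F7. F7 is cyclised with the chiral acid of step 7 (first half only, no deprotection needed; enantiomer selected for the drawn configuration) to 19.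

**Step 3.** The first alkylation of the dianion may not be selective for the oxygen remote from bromine, which would give the regioisomeric benzodioxane.

Fallback, from 1 back to 8: the two oxygens are introduced at different times. The phenol of 1 is protected (4-MeOC6H4CH2Cl, K2CO3, DMF) to give 3-bromo-2-[(4-methoxyphenyl)methoxy]-5-methylbenzaldehyde F8. Baeyer–Villiger oxidation (mCPBA, CH2Cl2) gives 3-bromo-2-[(4-methoxyphenyl)methoxy]-5-methylphenyl formate F9, and methanolysis (K2CO3, MeOH) gives 3-bromo-2-[(4-methoxyphenyl)methoxy]-5-methylphenol F10. Alkylation with tosylate 6 (K2CO3, DMF, 50 °C) gives (2R)-2-({3-bromo-2-[(4-methoxyphenyl)methoxy]-5-methylphenoxy}methyl)-3,3-dimethyloxirane F11. DDQ (CH2Cl2, pH 7 buffer) frees 2-bromo-6-{[(2R)-3,3-dimethyloxiran-2-yl]methoxy}-4-methylphenol F12. K2CO3 in DMF at 60 °C closes F12 to 8 by the same 6-exo opening.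

## Further compounds

F1 | step 7 | 3-[(2S)-2-(2-hydroxypropan-2-yl)-6-methyl-2,3-dihydro-1,4-benzodioxin-8-yl]-5-(methoxymethoxy)-2-(prop-1-en-2-yl)-2,3-dihydro-1H-indene-4-carbaldehyde (mixture at C2 and C3) | C=C(C)C1Cc2ccc(OCOC)c(C=O)c2C1c1cc(C)cc2c1O[C@H](C(C)(C)O)CO2
F2 | step 7 | (3S)-3-[(2S)-2-(2-hydroxypropan-2-yl)-6-methyl-2,3-dihydro-1,4-benzodioxin-8-yl]-5-(methoxymethoxy)-2-(propan-2-ylidene)-2,3-dihydro-1H-indene-4-carbaldehyde | CC(C)=C1Cc2ccc(OCOC)c(C=O)c2[C@H]1c1cc(C)cc2c1O[C@H](C(C)(C)O)CO2
F3 | step 6 | lithium [5-(methoxymethoxy)-2-(3-methylbut-2-en-1-yl)phenyl][methyl(2-(dimethylamino)ethyl)amino]methanolate | COCOc1ccc(CC=C(C)C)c(c1)C(O[Li])N(C)CCN(C)C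
F4 | step 6 | ring-lithiated derivative of F3 (lithium between the amino alkoxide carbon and the OMOM carbon) | COCOc1ccc(CC=C(C)C)c(C(O[Li])N(C)CCN(C)C)c1[Li]
F5 | step 6 | 3-(methoxymethoxy)-6-(3-methylbut-2-en-1-yl)benzene-1,2-dicarbaldehyde | COCOc1ccc(CC=C(C)C)c(C=O)c1C=O
F6 | step 6 | 3-hydroxy-6-(3-methylbut-2-en-1-yl)benzene-1,2-dicarbaldehyde | Oc1ccc(CC=C(C)C)c(C=O)c1C=O
F7 | step 6 | 3-[(2S)-2-(2-hydroxypropan-2-yl)-6-methyl-2,3-dihydro-1,4-benzodioxin-8-yl]-4-(3-methylbut-2-en-1-yl)-1,3-dihydro-2-benzofuran-1,7-diol | Oc1ccc(CC=C(C)C)c2c1C(O)OC2c1cc(C)cc2c1O[C@H](C(C)(C)O)CO2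
F8 | step 3 | 3-bromo-2-[(4-methoxyphenyl)methoxy]-5-methylbenzaldehyde | COc1ccc(COc2c(Br)cc(C)cc2C=O)cc1
F9 | step 3 | 3-bromo-2-[(4-methoxyphenyl)methoxy]-5-methylphenyl formate | COc1ccc(COc2c(Br)cc(C)cc2OC=O)cc1
F10 | step 3 | 3-bromo-2-[(4-methoxyphenyl)methoxy]-5-methylphenol | COc1ccc(COc2c(Br)cc(C)cc2O)cc1
F11 | step 3 | (2R)-2-({3-bromo-2-[(4-methoxyphenyl)methoxy]-5-methylphenoxy}methyl)-3,3-dimethyloxirane | COc1ccc(COc2c(Br)cc(C)cc2OC[C@H]2OC2(C)C)cc1
F12 | step 3 | 2-bromo-6-{[(2R)-3,3-dimethyloxiran-2-yl]methoxy}-4-methylphenol | Cc1cc(Br)c(O)c(OC[C@H]2OC2(C)C)c1
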